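**Plan**

- **Cuts:** after the acid/ester switch, C2–C3 and then C6–CH3 are cut on the intact 1,2-dioxane. O2–C3 and O1–C6 are then cut together, which releases H2O2 and an open 1,4-keto aldehyde (C3–C14). The chain is cut at C5–C6, C8–C9, C13=C14 and C10–C11.
- **Enabling feature:** ring carbon C6 (bonded to O1, CH3, C5, C7) and ring carbon C3 (bonded to O2, H, C4, C2) each carry one peroxide oxygen. Without the methyl and the acetic acid arm they are a ketone and an aldehyde carbon, and each can form a planar, oxygen-stabilised peroxycarbenium ion within the six-membered ring. The C4 methyl carbon is the only stereocentre between them.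
- **Forward order:** C10–C11 (acetylide alkylation), C13=C14 (HWE), C8–C9 (conjugate addition) and C5–C6 (amide acylation) are joined first. The only ring, the 1,2-dioxane, is then closed with H2O2/MeOH, and the C6 methyl and the C2–C3 bond are added to the finished ring last.
- **Stereochemistry:** C4 and C12 come from one purchased (R)-bromo alcohol and C8 from a benzyloxazolidinone auxiliary. C6 and then C3 come from axial attack on the ring cations, relayed from the C4 methyl, so isomer mixtures converge. Both (E)-alkenes come from the HWE reaction and from syn-hydrozirconation.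

Key step: step 14

Remark: locants C1–C14 are those of the target chain (C1 carboxyl, C3–C6 ring carbons, O2 on C3, O1 on C6, C14 bearing phenyl), and ring names keep these locants. Acetal-type ring carbons are assumed to be carried as isomer mixtures until each is ionised.

**Route**

Step 1
Reactants: 1 (R)-3-bromo-2-methylpropan-1-ol
Product: 2 (R)-(3-bromo-2-methylpropoxy)(tert-butyl)dimethylsilane
Conditions: TBSCl, imidazole, CH2Cl2, 0 °C → rt
Reagents that add atoms: tert-butyldimethylsilyl chloride, CC(C)(C)[Si](C)(C)Cl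
Why: Imidazole-promoted O-silylation of a primary alcohol, in which neither the stereocentre nor the primary bromide takes part.

Step 2
Reactants: 2 (R)-(3-bromo-2-methylpropoxy)(tert-butyl)dimethylsilane
Product: 3 (R)-tert-butyl(3-iodo-2-methylpropoxy)dimethylsilane
Conditions: NaI, acetone, reflux
Reagents that add atoms: sodium iodide, [Na+].[I-]
Why: Finkelstein reaction, an SN2 exchange at the primary carbon driven by precipitation of NaBr, which supplies the halide needed for both the alkylation and the later iodine-lithium exchange without touching the stereocentre.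

Step 3
Reactants: 3 (R)-tert-butyl(3-iodo-2-methylpropoxy)dimethylsilane; 4 ethynyltrimethylsilane
Product: 6 (S)-tert-butyldimethyl{[2-methyl-5-(trimethylsilyl)pent-4-yn-1-yl]oxy}silane, via lithium (trimethylsilyl)acetylide 5 (not isolated)
Conditions: 4, n-BuLi, THF, −78 °C; then 3, DMPU, −78 °C → rt
Reagents that add atoms: none
Why: SN2 alkylation of a lithium acetylide by a primary iodide in a dipolar cosolvent forms C10–C11, the silyl cap prevents proton shuffling, and the adjacent stereocentre (future C12) is not involved.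

Step 4
Reactants: 6 (S)-tert-butyldimethyl{[2-methyl-5-(trimethylsilyl)pent-4-yn-1-yl]oxy}silane
Product: 7 (S)-2-methyl-5-(trimethylsilyl)pent-4-yn-1-ol
Conditions: CSA (cat.), MeOH/CH2Cl2, 0 °C → rt
Reagents that add atoms: none
Why: Acid-catalysed methanolysis removes the primary O-silyl group, whereas the alkynyl C–Si bond, which is labile to base or fluoride, is stable to mild acid.

Step 5
Reactants: 7 (S)-2-methyl-5-(trimethylsilyl)pent-4-yn-1-ol
Product: 8 (S)-2-methyl-5-(trimethylsilyl)pent-4-ynal
Conditions: Dess–Martin periodinane, NaHCO3, CH2Cl2, 0 °C → rt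
Reagents that add atoms: none
Why: Buffered Dess–Martin oxidation stops at the aldehyde under near-neutral conditions, so the α-methyl centre should not enolise if the product is used promptly.

Step 6
Reactants: 8 (S)-2-methyl-5-(trimethylsilyl)pent-4-ynal; 9 diethyl benzylphosphonate
Product: 12 [(1E,3S)-3-methylhex-1-en-5-yn-1-yl]benzene, via sodium phosphonate carbanion 10 (not isolated), via C-silylated enyne 11 (not isolated)
Conditions: 9, NaHMDS, THF, 0 °C; then 8, −78 °C → rt; then MeOH, K2CO3 (cat.), rt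
Reagents that add atoms: none
Why: Horner–Wadsworth–Emmons olefination with the aryl-stabilised phosphonate anion gives the (E)-styrene C13=C14, adding the aldehyde to the preformed anion at −78 °C limits epimerisation at C12, and methanolysis in the same flask removes the alkynyl silane.

Step 7
Reactants: 12 [(1E,3S)-3-methylhex-1-en-5-yn-1-yl]benzene
Product: 14 [(1E,3S,5E)-6-iodo-3-methylhexa-1,5-dien-1-yl]benzene, via alkenylzirconocene 13 (not isolated)
Conditions: Cp2Zr(H)Cl, THF, rt, dark; then I2, 0 °C
Reagents that add atoms: iodine, II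
Why: Hydrozirconation–iodination, in which syn addition of Zr–H places the metal on the terminal alkyne carbon much faster than any reaction at the 1,2-disubstituted styrene, and iodinolysis with retention gives the (E)-iodide.

Step 8
Reactants: 14 [(1E,3S,5E)-6-iodo-3-methylhexa-1,5-dien-1-yl]benzene; 15 4-benzyl-3-[(E)-but-2-enoyl]oxazolidin-2-one (enantiomer chosen for the C8 configuration of 19)
Product: 19 4-benzyl-3-[(3R,4E,7S,8E)-3,7-dimethyl-9-phenylnona-4,8-dienoyl]oxazolidin-2-one, via alkenyllithium 16 (not isolated), via alkenylmagnesium bromide 17 (not isolated), via alkenylcopper reagent 18 (not isolated)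
Conditions: 14, t-BuLi (2 equiv), Et2O, −78 °C; MgBr2·OEt2, −78 → 0 °C; CuBr·SMe2 (1 equiv), THF/Me2S, −40 °C; then 15, −78 → −20 °C
Reagents that add atoms: none
Why: Auxiliary-controlled conjugate addition of an organocopper–magnesium reagent, in which exchange and both transmetallations keep the (E)-geometry and magnesium chelates the two imide carbonyls, so the s-cis crotonoyl unit is attacked at its β-carbon on the face away from the benzyl group, forming C8–C9 and, with the chosen enantiomer of 15, setting (8R).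

Step 9
Reactants: 19 4-benzyl-3-[(3R,4E,7S,8E)-3,7-dimethyl-9-phenylnona-4,8-dienoyl]oxazolidin-2-one
Product: 20 (3R,4E,7S,8E)-N-methoxy-N,3,7-trimethyl-9-phenylnona-4,8-dienamide
Conditions: MeNH(OMe)·HCl, AlMe3, CH2Cl2, 0 °C → rt
Reagents that add atoms: N,O-dimethylhydroxylamine hydrochloride, CNOC.Cl
Why: Aluminium amide transamination of an N-acyloxazolidinone, in which the exocyclic carbonyl without an α-branch is attacked preferentially, the auxiliary is released for recovery, and C8 and the alkenes are untouched.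

Step 10
Reactants: 3 (R)-tert-butyl(3-iodo-2-methylpropoxy)dimethylsilane; 20 (3R,4E,7S,8E)-N-methoxy-N,3,7-trimethyl-9-phenylnona-4,8-dienamide
Product: 22 (2S,6R,7E,10S,11E)-1-[(tert-butyldimethylsilyl)oxy]-2,6,10-trimethyl-12-phenyldodeca-7,11-dien-4-one, via alkyllithium 21 (not isolated)
Conditions: 3, t-BuLi (2 equiv), Et2O, −78 °C; then 20, −78 → 0 °C
Reagents that add atoms: none
Why: Weinreb ketone synthesis, in which fast iodine-lithium exchange gives the primary alkyllithium and the chelated tetrahedral adduct survives until the quench, so a single addition forms C5–C6 and brings in C4 with the configuration of 3.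

Step 11
Reactants: 22 (2S,6R,7E,10S,11E)-1-[(tert-butyldimethylsilyl)oxy]-2,6,10-trimethyl-12-phenyldodeca-7,11-dien-4-one
Product: 23 (2S,6R,7E,10S,11E)-1-hydroxy-2,6,10-trimethyl-12-phenyldodeca-7,11-dien-4-one
Conditions: TBAF, THF, 0 °C → rt
Reagents that add atoms: none
Why: Fluoride-induced Si–O cleavage, safe here because both stereocentres near the ketone (C4 and C8) are β to it and no β-leaving group is present.

Step 12
Reactants: 23 (2S,6R,7E,10S,11E)-1-hydroxy-2,6,10-trimethyl-12-phenyldodeca-7,11-dien-4-one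
Product: 24 (2S,6R,7E,10S,11E)-2,6,10-trimethyl-4-oxo-12-phenyldodeca-7,11-dienal (used crude)
Conditions: Dess–Martin periodinane, NaHCO3, CH2Cl2, 0 °C
Reagents that add atoms: none
Why: Buffered Dess–Martin oxidation of the open hydroxy ketone form gives the 1,4-keto aldehyde without acid or base strong enough to enolise C4 or to start Paal–Knorr dehydration.

Step 13
Reactants: 24 (2S,6R,7E,10S,11E)-2,6,10-trimethyl-4-oxo-12-phenyldodeca-7,11-dienal
Product: 26 (4S)-6-[(2R,3E,6S,7E)-2,6-dimethyl-8-phenylocta-3,7-dien-1-yl]-3,6-dimethoxy-4-methyl-1,2-dioxane (all C3/C6 isomers), via 1,2-dioxane-3,6-diol 25 (not isolated)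
Conditions: urea·H2O2 (1.5 equiv), MeOH, 3 Å MS, 0 °C; then Sc(OTf)3 (10 mol %), 0 °C → rt
Reagents that add atoms: hydrogen peroxide (as its urea adduct), OO; methanol, CO
Why: Perhydrolysis of a 1,4-dicarbonyl compound followed by acid-catalysed acetal exchange, the chemistry by which 1,4-diketones give 1,2-dioxane-3,6-diols and ketones give α-methoxy hydroperoxides: H2O2 masks the aldehyde before any acid is present, the hydroperoxide closes 6-exo-trig on the ketone to 25, and methanol caps both hemiacetal carbons, whose configurations do not matter because both are ionised later.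

Step 14
Reactants: 26 (4S)-6-[(2R,3E,6S,7E)-2,6-dimethyl-8-phenylocta-3,7-dien-1-yl]-3,6-dimethoxy-4-methyl-1,2-dioxane (all C3/C6 isomers)
Product: 28 (4S,6R)-6-[(2R,3E,6S,7E)-2,6-dimethyl-8-phenylocta-3,7-dien-1-yl]-3-methoxy-4,6-dimethyl-1,2-dioxane (C3 anomers), via C6 peroxycarbenium ion 27 (not isolated)
Conditions: AlMe3 (3 equiv), then TMSOTf (0.2 equiv), CH2Cl2 (dilute), −78 → −40 °C
Reagents that add atoms: trimethylaluminium, C[Al](C)C
Why: Proposed new method: the Lewis acid pair removes the C6 methoxy group from every isomer of 26, so all of them collapse to the same planar O1=C6 peroxycarbenium ion 27, which a methylaluminium species then alkylates at carbon. The closest known reactions are the Lewis acid-mediated allylation and silyl ketene acetal alkylation of ketone-derived 3-alkoxy-1,2-dioxanes and 1,2-dioxolanes, and the AlMe3 C-methylation of lactol-derived oxocarbenium ions beside an intact peroxide, whereas methyl transfer from aluminium to a peroxycarbenium ion has not been described. No ring is closed, because the dioxane exists since step 13 and only the C6–CH3 bond is formed. The new quaternary centre C6 is controlled by the C4 methyl through 1,3-induction: in the half-chair with this methyl pseudo-equatorial, only attack along the axial line on the face of the C4 hydrogen leads to a chair, which places the new methyl axial and trans to the C4 methyl and the C7 chain equatorial and cis to it, i.e. (6R). The step needs site selectivity for C6 over C3, secured because the dialkyl-substituted ketal carbon ionises far more readily than the secondary acetal carbon. It also needs chemoselectivity over the O–O bond and the alkenes, secured by the low temperature, the low nucleophilicity of AlMe3 towards dialkyl peroxides, and the fact that C9=C10 could reach C6 only through a four-membered or 5-endo closure.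

Step 15
Reactants: 28 (4S,6R)-6-[(2R,3E,6S,7E)-2,6-dimethyl-8-phenylocta-3,7-dien-1-yl]-3-methoxy-4,6-dimethyl-1,2-dioxane (C3 anomers); 29 1-(tert-butyldimethylsilyloxy)-1-methoxyethene
Product: 31 methyl 2-{(3S,4S,6R)-6-[(2R,3E,6S,7E)-2,6-dimethyl-8-phenylocta-3,7-dien-1-yl]-4,6-dimethyl-1,2-dioxan-3-yl}acetate, via C3 peroxycarbenium ion 30 (not isolated)
Conditions: 29 (3 equiv), TiCl4 (1.1 equiv), CH2Cl2, −78 °C
Reagents that add atoms: none
Why: Mukaiyama-type alkylation of a peroxyacetal by a silyl ketene acetal through a peroxycarbenium ion, known for acyclic aldehyde-derived peroxyacetals and for cyclic 3-alkoxy peroxides; both anomers give ion 30, the quaternary C6 holds the half-chair with the C4 methyl and the C7 chain equatorial, and axial attack forms C2–C3 cis to the C4 methyl, i.e. (3S).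

Step 16
Reactants: 31 methyl 2-{(3S,4S,6R)-6-[(2R,3E,6S,7E)-2,6-dimethyl-8-phenylocta-3,7-dien-1-yl]-4,6-dimethyl-1,2-dioxan-3-yl}acetate
Product: 33 2-{(3S,4S,6R)-6-[(2R,3E,6S,7E)-2,6-dimethyl-8-phenylocta-3,7-dien-1-yl]-4,6-dimethyl-1,2-dioxan-3-yl}acetic acid (CNP0179089.2), via lithium carboxylate 32 (not isolated)
Conditions: LiOH, THF/H2O, 0 °C; then 1 M HCl to pH 3
Reagents that add atoms: lithium hydroxide, [Li+].[OH-]
Why: Saponification of an unhindered methyl ester at 0 °C is faster than β-elimination of the peroxide, so the O–O bond and C3 should be preserved, and cold dilute acid liberates the free acid.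

**Compound list**

1 | (R)-3-bromo-2-methylpropan-1-ol | BrC[C@H](C)CO | starting material
2 | (R)-(3-bromo-2-methylpropoxy)(tert-butyl)dimethylsilane | BrC[C@H](C)CO[Si](C)(C)C(C)(C)C | intermediate
3 | (R)-tert-butyl(3-iodo-2-methylpropoxy)dimethylsilane | IC[C@H](C)CO[Si](C)(C)C(C)(C)C | intermediate
4 | ethynyltrimethylsilane | C#C[Si](C)(C)C | starting material
5 | lithium (trimethylsilyl)acetylide (in situ) | [Li]C#C[Si](C)(C)C | intermediate
6 | (S)-tert-butyldimethyl{[2-methyl-5-(trimethylsilyl)pent-4-yn-1-yl]oxy}silane | C[Si](C)(C)C#CC[C@H](C)CO[Si](C)(C)C(C)(C)C | intermediate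
7 | (S)-2-methyl-5-(trimethylsilyl)pent-4-yn-1-ol | C[Si](C)(C)C#CC[C@H](C)CO | intermediate
8 | (S)-2-methyl-5-(trimethylsilyl)pent-4-ynal | C[Si](C)(C)C#CC[C@H](C)C=O | intermediate
9 | diethyl benzylphosphonate | CCOP(=O)(Cc1ccccc1)OCC | starting material
10 | sodium salt of the benzylic carbanion of 9 (in situ) | [Na+].CCOP(=O)([CH-]c1ccccc1)OCC | intermediate
11 | trimethyl[(4S,5E)-4-methyl-6-phenylhex-5-en-1-yn-1-yl]silane (in situ) | C[Si](C)(C)C#CC[C@H](C)/C=C/c1ccccc1 | intermediate
12 | [(1E,3S)-3-methylhex-1-en-5-yn-1-yl]benzene | C#CC[C@H](C)/C=C/c1ccccc1 | intermediate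
13 | chloro[(1E,4S,5E)-4-methyl-6-phenylhexa-1,5-dien-1-yl]zirconocene (in situ) | Cl[Zr](/C=C/C[C@H](C)/C=C/c1ccccc1)(C1C=CC=C1)C1C=CC=C1 | intermediate
14 | [(1E,3S,5E)-6-iodo-3-methylhexa-1,5-dien-1-yl]benzene | I/C=C/C[C@H](C)/C=C/c1ccccc1 | intermediate
15 | 4-benzyl-3-[(E)-but-2-enoyl]oxazolidin-2-one (one enantiomer; auxiliary stereocentre left unspecified in the SMILES of 15 and 19) | C/C=C/C(=O)N1C(Cc2ccccc2)COC1=O | starting material
16 | (1E,4S,5E)-4-methyl-6-phenylhexa-1,5-dien-1-yllithium (in situ) | [Li]/C=C/C[C@H](C)/C=C/c1ccccc1 | intermediate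
17 | (1E,4S,5E)-4-methyl-6-phenylhexa-1,5-dien-1-ylmagnesium bromide (in situ) | Br[Mg]/C=C/C[C@H](C)/C=C/c1ccccc1 | intermediate
18 | (1E,4S,5E)-4-methyl-6-phenylhexa-1,5-dien-1-ylcopper(I), MgBr2 complex (in situ) | [Cu]/C=C/C[C@H](C)/C=C/c1ccccc1 | intermediate
19 | 4-benzyl-3-[(3R,4E,7S,8E)-3,7-dimethyl-9-phenylnona-4,8-dienoyl]oxazolidin-2-one | C[C@H](/C=C/c1ccccc1)C/C=C/[C@H](C)CC(=O)N1C(Cc2ccccc2)COC1=O | intermediate
20 | (3R,4E,7S,8E)-N-methoxy-N,3,7-trimethyl-9-phenylnona-4,8-dienamide | C[C@H](/C=C/c1ccccc1)C/C=C/[C@H](C)CC(=O)N(C)OC | intermediate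
21 | (S)-3-[(tert-butyldimethylsilyl)oxy]-2-methylpropyllithium (in situ) | [Li]C[C@H](C)CO[Si](C)(C)C(C)(C)C | intermediate
22 | (2S,6R,7E,10S,11E)-1-[(tert-butyldimethylsilyl)oxy]-2,6,10-trimethyl-12-phenyldodeca-7,11-dien-4-one | C[C@H](/C=C/c1ccccc1)C/C=C/[C@H](C)CC(=O)C[C@H](C)CO[Si](C)(C)C(C)(C)C | intermediate
23 | (2S,6R,7E,10S,11E)-1-hydroxy-2,6,10-trimethyl-12-phenyldodeca-7,11-dien-4-one | C[C@H](/C=C/c1ccccc1)C/C=C/[C@H](C)CC(=O)C[C@H](C)CO | intermediate
24 | (2S,6R,7E,10S,11E)-2,6,10-trimethyl-4-oxo-12-phenyldodeca-7,11-dienal | C[C@H](/C=C/c1ccccc1)C/C=C/[C@H](C)CC(=O)C[C@H](C)C=O | intermediate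
25 | (4S)-6-[(2R,3E,6S,7E)-2,6-dimethyl-8-phenylocta-3,7-dien-1-yl]-4-methyl-1,2-dioxane-3,6-diol, all C3/C6 isomers (in situ) | C[C@H](/C=C/c1ccccc1)C/C=C/[C@H](C)CC1(O)C[C@H](C)C(O)OO1 | intermediate
26 | (4S)-6-[(2R,3E,6S,7E)-2,6-dimethyl-8-phenylocta-3,7-dien-1-yl]-3,6-dimethoxy-4-methyl-1,2-dioxane, all C3/C6 isomers | C[C@H](/C=C/c1ccccc1)C/C=C/[C@H](C)CC1(OC)C[C@H](C)C(OC)OO1 | intermediate
27 | C6 (O1=C6) peroxycarbenium ion from 26 (in situ) | C[C@H](/C=C/c1ccccc1)C/C=C/[C@H](C)CC1=[O+]OC(OC)[C@@H](C)C1 | intermediate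
28 | (4S,6R)-6-[(2R,3E,6S,7E)-2,6-dimethyl-8-phenylocta-3,7-dien-1-yl]-3-methoxy-4,6-dimethyl-1,2-dioxane, C3 anomers | C[C@H](/C=C/c1ccccc1)C/C=C/[C@H](C)C[C@]1(C)C[C@H](C)C(OC)OO1 | intermediate
29 | 1-(tert-butyldimethylsilyloxy)-1-methoxyethene | C=C(OC)O[Si](C)(C)C(C)(C)C | starting material
30 | C3 (O2=C3) peroxycarbenium ion from 28 (in situ) | C[C@H](/C=C/c1ccccc1)C/C=C/[C@H](C)C[C@]1(C)C[C@H](C)C=[O+]O1 | intermediate
31 | methyl 2-{(3S,4S,6R)-6-[(2R,3E,6S,7E)-2,6-dimethyl-8-phenylocta-3,7-dien-1-yl]-4,6-dimethyl-1,2-dioxan-3-yl}acetate | C[C@H](/C=C/c1ccccc1)C/C=C/[C@H](C)C[C@]1(C)C[C@H](C)[C@H](CC(=O)OC)OO1 | intermediate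
32 | lithium salt of 33 (in situ) | C[C@H](/C=C/c1ccccc1)C/C=C/[C@H](C)C[C@]1(C)C[C@H](C)[C@H](CC(=O)[O-])OO1.[Li+] | intermediate
33 | 2-{(3S,4S,6R)-6-[(2R,3E,6S,7E)-2,6-dimethyl-8-phenylocta-3,7-dien-1-yl]-4,6-dimethyl-1,2-dioxan-3-yl}acetic acid (CNP0179089.2) | C[C@H](/C=C/c1ccccc1)C/C=C/[C@H](C)C[C@]1(C)C[C@H](C)[C@H](CC(=O)O)OO1 | target

**Step count**

Total step count: 16.
Longest linear sequence: 16 (steps 1–16). Iodide 3 enters twice, in steps 3 and 10, so no separate branch has to be prepared.

**Steps most likely to fail**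

**1. Step 14 (labelled new method).**
- What may go wrong:
  - methyl transfer to oxygen, with cleavage of the O–O bond
  - ionisation by loss of the ring peroxide oxygen instead of methoxide, with ring opening
  - proton loss from the cation at C5 or C7
  - competing ionisation at C3
  - weak facial selectivity
- The fallback uses known chemistry: electrophile-induced cyclisation of an unsaturated hydroperoxy acetal by cycloperoxymercuration–demercuration. It sets out from 23.
- Excess methylenetriphenylphosphorane (Wittig) should give (2S,6R,7E,10S,11E)-2,6,10-trimethyl-4-methylidene-12-phenyldodeca-7,11-dien-1-ol F1. Dess–Martin oxidation should then give (2S,6R,7E,10S,11E)-2,6,10-trimethyl-4-methylidene-12-phenyldodeca-7,11-dienal F2.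
- Urea·H2O2 with catalytic acid in methanol should convert this aldehyde into the C3 α-methoxy hydroperoxide F3.
- Hg(OAc)2 in CH2Cl2 should close the ring 6-exo at the 1,1-disubstituted alkene (Markovnikov O1–C6 bond) to the 6-(acetoxymercuriomethyl)-3-methoxy-1,2-dioxane F4. Alkaline NaBH4 should then turn the CH2Hg group into the C6 methyl.
- Little control at C6 is expected, so the product would be separated by chromatography from the (6S)-epimer of 28 F5. The route is rejoined at 28.

**2. Step 13.**
- What may go wrong: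
  - acid-induced Paal–Knorr dehydration to a furan
  - enolisation of the aldehyde, with loss of the C4 configuration
  - capture by methanol alone to a cyclic bis-acetal
  - over-perhydrolysis to hydroperoxy or oligomeric peroxides
- In the fallback the aldehyde is consumed before any acid is used, and the ring is closed by conjugate addition instead of acetalisation. It sets out from 24.
- An aldehyde-selective Wittig reaction with methyl (triphenylphosphoranylidene)acetate should give methyl (2E,4S,8R,9E,12S,13E)-4,8,12-trimethyl-6-oxo-14-phenyltetradeca-2,9,13-trienoate F6. Urea·H2O2/Sc(OTf)3 in methanol should give the C6 α-methoxy hydroperoxide enoate F7.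
- Et2NH in CF3CH2OH should close O2–C3 by 6-exo-trig peroxy-Michael addition. The 3,4-cis isomers, methyl 2-[(3S,4S)-6-methoxy-4-methyl-6-alkyl-1,2-dioxan-3-yl]acetate F8, would be separated.
- The methylation conditions of step 14 would then be applied to F8. It has only one ionisable carbon, and its ester is tolerated at −78 °C. The route is rejoined at 31.

**3. Step 15.**
- What may go wrong:
  - Lewis acid-induced heterolysis of the O–O bond
  - proton loss from the less stabilised secondary cation at C4, which scrambles that centre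
  - attack from the equatorial side next to the C4 methyl, which erodes the 3,4-cis selectivity
- In the fallback C2–C3 is made by olefination and O2–C3 by conjugate addition. It sets out from 28.
- Mild aqueous acid (AcOH/H2O/THF) should hydrolyse the acetal to the (4S,6R)-1,2-dioxan-3-ol F9. Through its open hydroperoxy aldehyde form, this should react with the neutral stabilised ylide methyl (triphenylphosphoranylidene)acetate to give the (6R)-hydroperoxy (E)-enoate F10.
- Et2NH in CF3CH2OH should then close the ring by peroxy-Michael addition.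
- Both C3 epimers are expected. The (3R)-epimer of 31 F11 would be separated and re-equilibrated under the same amine conditions through retro-Michael opening. The route is rejoined at 31.

**Further compounds**

F1 | step 14 | (2S,6R,7E,10S,11E)-2,6,10-trimethyl-4-methylidene-12-phenyldodeca-7,11-dien-1-ol | C[C@H](/C=C/c1ccccc1)C/C=C/[C@H](C)CC(=C)C[C@H](C)CO
F2 | step 14 | (2S,6R,7E,10S,11E)-2,6,10-trimethyl-4-methylidene-12-phenyldodeca-7,11-dienal | C[C@H](/C=C/c1ccccc1)C/C=C/[C@H](C)CC(=C)C[C@H](C)C=O
F3 | step 14 | (2S,6R,7E,10S,11E)-1-methoxy-2,6,10-trimethyl-4-methylidene-12-phenyldodeca-7,11-dien-1-yl hydroperoxide (C3 α-methoxy hydroperoxide, both epimers) | C[C@H](/C=C/c1ccccc1)C/C=C/[C@H](C)CC(=C)C[C@H](C)C(OC)OO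
F4 | step 14 | (4S)-6-(acetoxymercuriomethyl)-6-[(2R,3E,6S,7E)-2,6-dimethyl-8-phenylocta-3,7-dien-1-yl]-3-methoxy-4-methyl-1,2-dioxane | C[C@H](/C=C/c1ccccc1)C/C=C/[C@H](C)CC1(C[Hg]OC(C)=O)C[C@H](C)C(OC)OO1
F5 | step 14 | (4S,6S)-6-[(2R,3E,6S,7E)-2,6-dimethyl-8-phenylocta-3,7-dien-1-yl]-3-methoxy-4,6-dimethyl-1,2-dioxane ((6S)-epimer of 28) | C[C@H](/C=C/c1ccccc1)C/C=C/[C@H](C)C[C@@]1(C)C[C@H](C)C(OC)OO1
F6 | step 13 | methyl (2E,4S,8R,9E,12S,13E)-4,8,12-trimethyl-6-oxo-14-phenyltetradeca-2,9,13-trienoate | C[C@H](/C=C/c1ccccc1)C/C=C/[C@H](C)CC(=O)C[C@H](C)/C=C/C(=O)OC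
F7 | step 13 | methyl (2E,4S,8R,9E,12S,13E)-6-hydroperoxy-6-methoxy-4,8,12-trimethyl-14-phenyltetradeca-2,9,13-trienoate (C6 α-methoxy hydroperoxide enoate) | C[C@H](/C=C/c1ccccc1)C/C=C/[C@H](C)CC(OC)(OO)C[C@H](C)/C=C/C(=O)OC
F8 | step 13 | methyl 2-{(3S,4S)-6-[(2R,3E,6S,7E)-2,6-dimethyl-8-phenylocta-3,7-dien-1-yl]-6-methoxy-4-methyl-1,2-dioxan-3-yl}acetate (C6 epimers) | C[C@H](/C=C/c1ccccc1)C/C=C/[C@H](C)CC1(OC)C[C@H](C)[C@H](CC(=O)OC)OO1
F9 | step 15 | (4S,6R)-6-[(2R,3E,6S,7E)-2,6-dimethyl-8-phenylocta-3,7-dien-1-yl]-4,6-dimethyl-1,2-dioxan-3-ol | C[C@H](/C=C/c1ccccc1)C/C=C/[C@H](C)C[C@]1(C)C[C@H](C)C(O)OO1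
F10 | step 15 | methyl (2E,4S,6R,8R,9E,12S,13E)-6-hydroperoxy-4,6,8,12-tetramethyl-14-phenyltetradeca-2,9,13-trienoate | C[C@H](/C=C/c1ccccc1)C/C=C/[C@H](C)C[C@](OO)(C)C[C@H](C)/C=C/C(=O)OC
F11 | step 15 | methyl 2-{(3R,4S,6R)-6-[(2R,3E,6S,7E)-2,6-dimethyl-8-phenylocta-3,7-dien-1-yl]-4,6-dimethyl-1,2-dioxan-3-yl}acetate ((3R)-epimer of 31) | C[C@H](/C=C/c1ccccc1)C/C=C/[C@H](C)C[C@]1(C)C[C@H](C)[C@@H](CC(=O)OC)OO1
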